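**Retrosynthetic overview**
- The strategy rests on the tetrahydrofuran ring (O1, C2 carrying ring A, C3–CH3, C4–CH3, C5 carrying ring B): ring A and both methyl groups lie on one face and ring B alone on the other, so the single C2 carbinol centre can dictate C3, C4 and C5 through a flat 3,4-dimethylbutenolide.
- Disconnection 1: the C5–ring B bond, giving an all-cis anomeric sulfone (fragment 1) and the arylzinc of the complete side-chain aryl bromide (fragment 2).
- Disconnection 2: the five-membered oxygen ring, assembled as a butenolide from an (R)-propargylic alcohol, MeMgCl and CO2 (C3–CH3, C4–C5 and O1–C5 bonds); the alcohol comes from O-benzylvanillin and propynyl Grignard by enantioselective ynone reduction.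
- Fragment 2: C8' from ethyl (S)-lactate by Mitsunobu inversion, C7' by chelation-controlled reduction of a Weinreb-derived aryl ketone.
- Ring order: the butenolide is the only ring built (step 4) and is carried through lactone, lactol and sulfone to the tetrahydrofuran; rings A, B and C are bought.

Key step: step 4

Remark on the chemistry: in the oxazaborolidine reduction the aryl ring is taken as the large and the linear 1-propynyl group as the small ketone substituent, which is why the (R)-catalyst is specified for the (R)-carbinol.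

**Route**

Step 1
Reactants: 1 4-benzyloxy-3-methoxybenzaldehyde; 2 1-propynylmagnesium bromide
Product: 3 (±)-1-(4-benzyloxy-3-methoxyphenyl)but-2-yn-1-ol
Conditions: THF, 0 °C → rt
Reagents that add atoms: none
Why: Grignard 1,2-addition of the alkynylmagnesium to the aldehyde should give the propargylic alcohol; the new carbinol centre is racemic and is erased in step 2.

Step 2
Reactants: 3 (±)-1-(4-benzyloxy-3-methoxyphenyl)but-2-yn-1-ol
Product: 4 1-(4-benzyloxy-3-methoxyphenyl)but-2-yn-1-one
Conditions: activated MnO2, CH2Cl2, rt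
Reagents that add atoms: none
Why: MnO2 oxidation is selective for benzylic/propargylic alcohols and should leave the benzyl ether and the alkyne untouched.

Step 3
Reactants: 4 1-(4-benzyloxy-3-methoxyphenyl)but-2-yn-1-one
Product: 5 (R)-1-(4-benzyloxy-3-methoxyphenyl)but-2-yn-1-ol
Conditions: (R)-1-methyl-3,3-diphenyltetrahydro-1H,3H-pyrrolo[1,2-c][1,3,2]oxazaborole [(R)-Me-CBS, 20 mol %], catecholborane, CH2Cl2, −78 °C
Reagents that add atoms: none
Why: Corey–Bakshi–Shibata reduction, in which the ketone binds the catalyst boron on the side of the slim propynyl group and hydride is delivered under catalyst control, should set the (R)-carbinol (R because 1-propynyl outranks the aryl group).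

Step 4
Reactants: 5 (R)-1-(4-benzyloxy-3-methoxyphenyl)but-2-yn-1-ol
Product: 8 (R)-5-(4-benzyloxy-3-methoxyphenyl)-3,4-dimethylfuran-2(5H)-one, via oxamagnesacycle 6 (not isolated), via hydroxy acid 7 (not isolated)
Conditions: MeMgCl (4 equiv), CuI (20 mol %), toluene–THF, 0 °C → rt; CO2 (gas), −20 °C → rt; pH 5 phosphate buffer work-up
Reagents that add atoms: methylmagnesium chloride, C[Mg]Cl; carbon dioxide, O=C=O
Why: MeMgCl first deprotonates 5, and the magnesium alkoxide then steers a copper-catalysed anti-carbomagnesiation of the triple bond in which methyl goes to the alkyne carbon next to the carbinol and magnesium to the far carbon, giving the five-membered chelate 6. CO2 inserts into the vinyl C–Mg bond with retention of alkene geometry, so the new carboxyl group in 7 is cis to the carbinol. On buffered acidification the hydroxyl attacks the carboxyl carbon in a 5-exo-trig lactonisation that closes the butenolide ring of 8, so one flask makes the C3–CH3, C4–C5 and O1–C5 bonds of the later tetrahydrofuran (C5 from CO2). The closest known reaction type is the alkoxide-directed, CuI-catalysed anti-carbomagnesiation of propargylic alcohols with CO2 trapping to butenolides. No new stereocentre is formed: the (R)-carbinol is not ionised under the basic conditions, and the tetrasubstituted alkene geometry is fixed by the anti addition and the chelate. The step needs methyl on the proximal and carboxyl on the distal carbon cis to oxygen, which the chelating alkoxide of the substrate secures, and the pH 5 work-up spares the acid-sensitive p-alkoxybenzylic C–O bond.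

Step 5
Reactants: 8 (R)-5-(4-benzyloxy-3-methoxyphenyl)-3,4-dimethylfuran-2(5H)-one
Product: 9 (3S,4R,5S)-5-(4-benzyloxy-3-methoxyphenyl)-3,4-dimethyldihydrofuran-2(3H)-one (all-cis)
Conditions: H2 (4 atm), 5% Rh/Al2O3, EtOAc, rt
Reagents that add atoms: none
Why: heterogeneous syn hydrogenation should deliver both hydrogens to the butenolide face opposite the C5 aryl group, placing both methyls cis to ring A (C3 and C4 set together), while Rh/Al2O3 in neutral EtOAc has little tendency to cleave the O-benzyl or the benzylic lactone C–O bond.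

Step 6
Reactants: 9 (3S,4R,5S)-5-(4-benzyloxy-3-methoxyphenyl)-3,4-dimethyldihydrofuran-2(3H)-one
Product: 10 (3S,4R,5S)-5-(4-benzyloxy-3-methoxyphenyl)-3,4-dimethyltetrahydrofuran-2-ol (anomer mixture)
Conditions: i-Bu2AlH (DIBAL-H, 1.1 equiv), CH2Cl2, −78 °C
Reagents that add atoms: none
Why: partial lactone reduction with DIBAL-H stops at the aluminium hemiacetal at −78 °C, and the non-basic cold conditions should not epimerise the α-methyl centre.

Step 7
Reactants: 10 (3S,4R,5S)-5-(4-benzyloxy-3-methoxyphenyl)-3,4-dimethyltetrahydrofuran-2-ol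
Product: 11 (3S,4R,5S)-5-(4-benzyloxy-3-methoxyphenyl)-3,4-dimethyl-2-(phenylsulfonyl)tetrahydrofuran (anomer mixture)
Conditions: PhSO2H, CaCl2, CH2Cl2, rt
Reagents that add atoms: benzenesulfinic acid, O=S(O)c1ccccc1
Why: Ley-type exchange of the lactol hydroxyl for sulfinate through the oxocarbenium ion, driven by CaCl2 as water scavenger, should give the anomeric sulfone; its anomeric configuration is irrelevant because it is lost in step 13.

Step 8
Reactants: 12 ethyl (S)-lactate; 13 4-bromo-2-methoxyphenol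
Product: 14 ethyl (R)-2-(4-bromo-2-methoxyphenoxy)propanoate
Conditions: PPh3, DIAD, THF, 0 °C → rt
Reagents that add atoms: none
Why: Mitsunobu etherification displaces the activated lactate oxygen by the phenoxide in an SN2 step with clean inversion, turning the (S) centre into the (R) centre that becomes C8'.

Step 9
Reactants: 14 ethyl (R)-2-(4-bromo-2-methoxyphenoxy)propanoate
Product: 15 (R)-2-(4-bromo-2-methoxyphenoxy)-N-methoxy-N-methylpropanamide
Conditions: MeNHOMe·HCl, i-PrMgCl, THF, −20 → 0 °C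
Reagents that add atoms: N,O-dimethylhydroxylamine hydrochloride, CNOC.Cl
Why: Weinreb aminolysis of the ester by the chloromagnesium amide formed in situ is fast at low temperature and should not enolise the α-aryloxy centre or touch the aryl bromide.

Step 10
Reactants: 15 (R)-2-(4-bromo-2-methoxyphenoxy)-N-methoxy-N-methylpropanamide; 16 1-benzyloxy-4-bromo-2-methoxybenzene
Product: 18 (R)-1-(4-benzyloxy-3-methoxyphenyl)-2-(4-bromo-2-methoxyphenoxy)propan-1-one, via arylmagnesium bromide 17 (not isolated)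
Conditions: 16, Mg turnings, THF, 40 °C; then 15, THF, −78 → 0 °C; cold dilute acid quench
Reagents that add atoms: none
Why: Weinreb ketone synthesis, in which the chelated tetrahedral adduct holds until work-up so no over-addition occurs, and the low temperature with a cold quench protects the enolisable α-centre.

Step 11
Reactants: 18 (R)-1-(4-benzyloxy-3-methoxyphenyl)-2-(4-bromo-2-methoxyphenoxy)propan-1-one
Product: 19 (1S,2R)-1-(4-benzyloxy-3-methoxyphenyl)-2-(4-bromo-2-methoxyphenoxy)propan-1-ol (erythro)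
Conditions: Zn(BH4)2, Et2O, −20 → 0 °C
Reagents that add atoms: none
Why: Cram-chelate reduction, in which zinc bridges the carbonyl and aryloxy oxygens and hydride enters from the side of the α-hydrogen and not the α-methyl, should set the (1S) carbinol and thus the erythro pair.

Step 12
Reactants: 19 (1S,2R)-1-(4-benzyloxy-3-methoxyphenyl)-2-(4-bromo-2-methoxyphenoxy)propan-1-ol
Product: 20 tert-butyl{[(1S,2R)-1-(4-benzyloxy-3-methoxyphenyl)-2-(4-bromo-2-methoxyphenoxy)propyl]oxy}dimethylsilane (fragment 2)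
Conditions: TBSOTf, 2,6-lutidine, CH2Cl2, −78 → 0 °C
Reagents that add atoms: tert-butyldimethylsilyl trifluoromethanesulfonate, CC(C)(C)[Si](C)(C)OS(=O)(=O)C(F)(F)F
Why: silyl triflate silylation under hindered-base conditions masks the benzylic alcohol against the organolithium of step 13 without ionising the electron-rich benzylic centre.

Step 13
Reactants: 20 fragment 2 aryl bromide (2 equiv); 11 (3S,4R,5S)-5-(4-benzyloxy-3-methoxyphenyl)-3,4-dimethyl-2-(phenylsulfonyl)tetrahydrofuran
Product: 24 (2S,3R,4S,5S)-2-(4-benzyloxy-3-methoxyphenyl)-5-{4-[((1S,2R)-1-(4-benzyloxy-3-methoxyphenyl)-1-(tert-butyldimethylsilyloxy)propan-2-yl)oxy]-3-methoxyphenyl}-3,4-dimethyltetrahydrofuran, via aryllithium 21 (not isolated), via arylzinc bromide 22 (not isolated), via oxocarbenium ion 23 (not isolated)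
Conditions: 20, n-BuLi, THF, −78 °C; ZnBr2, −78 → 0 °C; then 11, THF, rt
Reagents that add atoms: none
Why: Ley-type substitution of an anomeric sulfone by an arylzinc, in which the zinc Lewis acid ionises the sulfone to the oxocarbenium ion and the aryl group should add to the face opposite the three cis substituents (two methyls and ring A), setting C5 trans to all of them.

Step 14
Reactants: 24 fully protected target
Product: 25 (1S,2R)-1-(4-benzyloxy-3-methoxyphenyl)-2-{4-[(2S,3S,4R,5S)-5-(4-benzyloxy-3-methoxyphenyl)-3,4-dimethyltetrahydrofuran-2-yl]-2-methoxyphenoxy}propan-1-ol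
Conditions: Bu4NF (TBAF), AcOH, THF, rt
Reagents that add atoms: none
Why: fluoride desilylation driven by the Si–F bond, buffered with acetic acid so the medium stays non-basic, should free the benzylic alcohol without touching the aryl ethers or the tetrahydrofuran.

Step 15
Reactants: 25 bis-benzyl ether of the target
Product: 26 CNP0171079.3, 4-[(2S,3R,4S,5S)-5-{4-[((1S,2R)-1-hydroxy-1-(4-hydroxy-3-methoxyphenyl)propan-2-yl)oxy]-3-methoxyphenyl}-3,4-dimethyltetrahydrofuran-2-yl]-2-methoxyphenol
Conditions: H2 (1 atm), 10% Pd/C, EtOAc, rt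
Reagents that add atoms: none
Why: catalytic hydrogenolysis under neutral conditions cleaves the two aryl benzyl ethers much faster than the benzylic C–O bonds of the tetrahydrofuran and the secondary benzylic alcohol, so stopping after two equivalents of H2 should give the target.

**Compound list**
1 | 4-benzyloxy-3-methoxybenzaldehyde | COc1cc(C=O)ccc1OCc1ccccc1 | starting material
2 | 1-propynylmagnesium bromide | CC#C[Mg]Br | starting material
3 | (±)-1-(4-benzyloxy-3-methoxyphenyl)but-2-yn-1-ol | CC#CC(O)c1ccc(OCc2ccccc2)c(OC)c1 | intermediate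
4 | 1-(4-benzyloxy-3-methoxyphenyl)but-2-yn-1-one | CC#CC(=O)c1ccc(OCc2ccccc2)c(OC)c1 | intermediate
5 | (R)-1-(4-benzyloxy-3-methoxyphenyl)but-2-yn-1-ol | CC#C[C@H](O)c1ccc(OCc2ccccc2)c(OC)c1 | intermediate
6 | (R)-5-(4-benzyloxy-3-methoxyphenyl)-3,4-dimethyl-2,5-dihydro-1,2-oxamagnesole (chelated vinylmagnesium alkoxide, drawn without its halide ligands) | CC1=C(C)[C@@H](c2ccc(OCc3ccccc3)c(OC)c2)O[Mg]1 | intermediate
7 | (2Z,4R)-4-(4-benzyloxy-3-methoxyphenyl)-4-hydroxy-2,3-dimethylbut-2-enoic acid | OC(=O)/C(C)=C(C)\[C@H](O)c1ccc(OCc2ccccc2)c(OC)c1 | intermediate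
8 | (R)-5-(4-benzyloxy-3-methoxyphenyl)-3,4-dimethylfuran-2(5H)-one | CC1=C(C)[C@@H](c2ccc(OCc3ccccc3)c(OC)c2)OC1=O | intermediate
9 | (3S,4R,5S)-5-(4-benzyloxy-3-methoxyphenyl)-3,4-dimethyldihydrofuran-2(3H)-one | COc1cc([C@H]2OC(=O)[C@@H](C)[C@H]2C)ccc1OCc1ccccc1 | intermediate
10 | (3S,4R,5S)-5-(4-benzyloxy-3-methoxyphenyl)-3,4-dimethyltetrahydrofuran-2-ol (anomer mixture) | COc1cc([C@H]2OC(O)[C@@H](C)[C@H]2C)ccc1OCc1ccccc1 | intermediate
11 | (3S,4R,5S)-5-(4-benzyloxy-3-methoxyphenyl)-3,4-dimethyl-2-(phenylsulfonyl)tetrahydrofuran (anomer mixture) | COc1cc([C@H]2OC(S(=O)(=O)c3ccccc3)[C@@H](C)[C@H]2C)ccc1OCc1ccccc1 | intermediate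
12 | ethyl (S)-lactate | CCOC(=O)[C@H](C)O | starting material
13 | 4-bromo-2-methoxyphenol | COc1cc(Br)ccc1O | starting material
14 | ethyl (R)-2-(4-bromo-2-methoxyphenoxy)propanoate | CCOC(=O)[C@@H](C)Oc1ccc(Br)cc1OC | intermediate
15 | (R)-2-(4-bromo-2-methoxyphenoxy)-N-methoxy-N-methylpropanamide | CON(C)C(=O)[C@@H](C)Oc1ccc(Br)cc1OC | intermediate
16 | 1-benzyloxy-4-bromo-2-methoxybenzene | COc1cc(Br)ccc1OCc1ccccc1 | starting material
17 | (4-benzyloxy-3-methoxyphenyl)magnesium bromide | COc1cc([Mg]Br)ccc1OCc1ccccc1 | intermediate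
18 | (R)-1-(4-benzyloxy-3-methoxyphenyl)-2-(4-bromo-2-methoxyphenoxy)propan-1-one | COc1cc(Br)ccc1O[C@H](C)C(=O)c1ccc(OCc2ccccc2)c(OC)c1 | intermediate
19 | (1S,2R)-1-(4-benzyloxy-3-methoxyphenyl)-2-(4-bromo-2-methoxyphenoxy)propan-1-ol | COc1cc(Br)ccc1O[C@H](C)[C@@H](O)c1ccc(OCc2ccccc2)c(OC)c1 | intermediate
20 | tert-butyl{[(1S,2R)-1-(4-benzyloxy-3-methoxyphenyl)-2-(4-bromo-2-methoxyphenoxy)propyl]oxy}dimethylsilane | COc1cc(Br)ccc1O[C@H](C)[C@@H](O[Si](C)(C)C(C)(C)C)c1ccc(OCc2ccccc2)c(OC)c1 | intermediate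
21 | aryllithium from 20 (lithium in place of bromine) | COc1cc([Li])ccc1O[C@H](C)[C@@H](O[Si](C)(C)C(C)(C)C)c1ccc(OCc2ccccc2)c(OC)c1 | intermediate
22 | arylzinc bromide from 21 | COc1cc([Zn]Br)ccc1O[C@H](C)[C@@H](O[Si](C)(C)C(C)(C)C)c1ccc(OCc2ccccc2)c(OC)c1 | intermediate
23 | 3,4,5-all-cis 5-(4-benzyloxy-3-methoxyphenyl)-3,4-dimethyl-4,5-dihydro-3H-furan-1-ium (oxocarbenium ion) | COc1cc([C@H]2[O+]=C[C@@H](C)[C@H]2C)ccc1OCc1ccccc1 | intermediate
24 | (2S,3R,4S,5S)-2-(4-benzyloxy-3-methoxyphenyl)-5-{4-[((1S,2R)-1-(4-benzyloxy-3-methoxyphenyl)-1-(tert-butyldimethylsilyloxy)propan-2-yl)oxy]-3-methoxyphenyl}-3,4-dimethyltetrahydrofuran | COc1cc([C@H]2O[C@H](c3ccc(O[C@H](C)[C@@H](O[Si](C)(C)C(C)(C)C)c4ccc(OCc5ccccc5)c(OC)c4)c(OC)c3)[C@@H](C)[C@H]2C)ccc1OCc1ccccc1 | intermediate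
25 | (1S,2R)-1-(4-benzyloxy-3-methoxyphenyl)-2-{4-[(2S,3S,4R,5S)-5-(4-benzyloxy-3-methoxyphenyl)-3,4-dimethyltetrahydrofuran-2-yl]-2-methoxyphenoxy}propan-1-ol | COc1cc([C@H]2O[C@H](c3ccc(O[C@H](C)[C@@H](O)c4ccc(OCc5ccccc5)c(OC)c4)c(OC)c3)[C@@H](C)[C@H]2C)ccc1OCc1ccccc1 | intermediate
26 | CNP0171079.3, 4-[(2S,3R,4S,5S)-5-{4-[((1S,2R)-1-hydroxy-1-(4-hydroxy-3-methoxyphenyl)propan-2-yl)oxy]-3-methoxyphenyl}-3,4-dimethyltetrahydrofuran-2-yl]-2-methoxyphenol | COc1cc([C@H]2O[C@H](c3ccc(O[C@H](C)[C@@H](O)c4ccc(O)c(OC)c4)c(OC)c3)[C@@H](C)[C@H]2C)ccc1O | target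

**Step count**
Total: 15 steps. Longest linear sequence: 10 steps (steps 1–7, then 13, 14 and 15); fragment 2 takes steps 8–12.

**Steps most likely to fail**

Step 4 (butenolide annulation). Methyl transfer to the internal alkyne may be slow, and the CO2 capture may be inefficient, through protonation of the vinylmagnesium during gassing or attack of surplus MeMgCl on the forming carboxylate. The fallback sets out from 5 and returns at 8. The same CuI-catalysed anti-carbomagnesiation is quenched with I2, the most forgiving electrophile for the chelated vinylmagnesium, to give (1R,2Z)-1-(4-benzyloxy-3-methoxyphenyl)-3-iodo-2-methylbut-2-en-1-ol F1. F1 is then closed by palladium-catalysed cyclocarbonylation (PdCl2(PPh3)2, CO, K2CO3, THF, 50 °C), in which the acylpalladium is captured by the cis hydroxyl, so the lactone carbonyl comes from CO and not from CO2.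

Step 5 (hydrogenation). Saturation of the tetrasubstituted alkene may be slow enough for hydrogenolysis of the O-benzyl group or of the benzylic lactone C–O bond to compete, or face control at the α-carbon may be incomplete. The fallback sets out from 8 and returns at 9. Conjugate reduction with nickel boride generated from NiCl2·6H2O and NaBH4 (MeOH, 0 °C) needs no hydrogen pressure and leaves benzyl ethers alone; it should place the C4 methyl cis to the aryl group. If C3 comes out trans, as (3R,4R,5S)-5-(4-benzyloxy-3-methoxyphenyl)-3,4-dimethyldihydrofuran-2(3H)-one F2, the lactone is enolised with LiN(i-Pr)2 (THF, −78 °C) and protonated kinetically with a bulky phenol on the face away from the C4 methyl and the aryl ring, which should return the all-cis lactone 9.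

Step 13 (fragment union). The bulky, heavily functionalised arylzinc may react slowly with the hindered oxocarbenium ion, so that elimination to the dihydrofuran (with loss of the adjacent methyl centre) or erosion of face selectivity takes over. The fallback sets out from 13 and 11 and returns at 25, building the side chain after the coupling so that a small, cheap arylzinc can be used in excess.
- Phenol 13 is silylated (i-Pr3SiCl, imidazole, DMF) to (4-bromo-2-methoxyphenoxy)triisopropylsilane F3.
- F3 is converted with n-BuLi and then ZnBr2 into its arylzinc and coupled with sulfone 11 to give (2S,3R,4S,5S)-2-(4-benzyloxy-3-methoxyphenyl)-5-[3-methoxy-4-(triisopropylsilyloxy)phenyl]-3,4-dimethyltetrahydrofuran F4.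
- Bu4NF frees (2S,3R,4S,5S)-2-(4-benzyloxy-3-methoxyphenyl)-5-(4-hydroxy-3-methoxyphenyl)-3,4-dimethyltetrahydrofuran F5.
- Mitsunobu etherification of F5 with ethyl (S)-lactate 12 (PPh3, DIAD) gives ethyl (R)-2-{4-[(2S,3S,4R,5S)-5-(4-benzyloxy-3-methoxyphenyl)-3,4-dimethyltetrahydrofuran-2-yl]-2-methoxyphenoxy}propanoate F6.
- MeNHOMe·HCl with i-PrMgCl turns F6 into (R)-2-{4-[(2S,3S,4R,5S)-5-(4-benzyloxy-3-methoxyphenyl)-3,4-dimethyltetrahydrofuran-2-yl]-2-methoxyphenoxy}-N-methoxy-N-methylpropanamide F7.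
- Addition of Grignard reagent 17 gives (R)-1-(4-benzyloxy-3-methoxyphenyl)-2-{4-[(2S,3S,4R,5S)-5-(4-benzyloxy-3-methoxyphenyl)-3,4-dimethyltetrahydrofuran-2-yl]-2-methoxyphenoxy}propan-1-one F8.
- Chelation-controlled reduction of F8 with Zn(BH4)2 should give 25, which rejoins the route before step 15.

**Further compounds**
F1 | step 4 | (1R,2Z)-1-(4-benzyloxy-3-methoxyphenyl)-3-iodo-2-methylbut-2-en-1-ol | I/C(C)=C(C)\[C@H](O)c1ccc(OCc2ccccc2)c(OC)c1
F2 | step 5 | (3R,4R,5S)-5-(4-benzyloxy-3-methoxyphenyl)-3,4-dimethyldihydrofuran-2(3H)-one | COc1cc([C@H]2OC(=O)[C@H](C)[C@H]2C)ccc1OCc1ccccc1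
F3 | step 13 | (4-bromo-2-methoxyphenoxy)triisopropylsilane | COc1cc(Br)ccc1O[Si](C(C)C)(C(C)C)C(C)C
F4 | step 13 | (2S,3R,4S,5S)-2-(4-benzyloxy-3-methoxyphenyl)-5-[3-methoxy-4-(triisopropylsilyloxy)phenyl]-3,4-dimethyltetrahydrofuran | COc1cc([C@H]2O[C@H](c3ccc(O[Si](C(C)C)(C(C)C)C(C)C)c(OC)c3)[C@@H](C)[C@H]2C)ccc1OCc1ccccc1
F5 | step 13 | (2S,3R,4S,5S)-2-(4-benzyloxy-3-methoxyphenyl)-5-(4-hydroxy-3-methoxyphenyl)-3,4-dimethyltetrahydrofuran | COc1cc([C@H]2O[C@H](c3ccc(O)c(OC)c3)[C@@H](C)[C@H]2C)ccc1OCc1ccccc1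
F6 | step 13 | ethyl (R)-2-{4-[(2S,3S,4R,5S)-5-(4-benzyloxy-3-methoxyphenyl)-3,4-dimethyltetrahydrofuran-2-yl]-2-methoxyphenoxy}propanoate | COc1cc([C@H]2O[C@H](c3ccc(O[C@H](C)C(=O)OCC)c(OC)c3)[C@@H](C)[C@H]2C)ccc1OCc1ccccc1
F7 | step 13 | (R)-2-{4-[(2S,3S,4R,5S)-5-(4-benzyloxy-3-methoxyphenyl)-3,4-dimethyltetrahydrofuran-2-yl]-2-methoxyphenoxy}-N-methoxy-N-methylpropanamide | COc1cc([C@H]2O[C@H](c3ccc(O[C@H](C)C(=O)N(C)OC)c(OC)c3)[C@@H](C)[C@H]2C)ccc1OCc1ccccc1
F8 | step 13 | (R)-1-(4-benzyloxy-3-methoxyphenyl)-2-{4-[(2S,3S,4R,5S)-5-(4-benzyloxy-3-methoxyphenyl)-3,4-dimethyltetrahydrofuran-2-yl]-2-methoxyphenoxy}propan-1-one | COc1cc([C@H]2O[C@H](c3ccc(O[C@H](C)C(=O)c4ccc(OCc5ccccc5)c(OC)c4)c(OC)c3)[C@@H](C)[C@H]2C)ccc1OCc1ccccc1
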